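A direct plan would buy rings A and B and close ring C at C3–C4.
Aldehyde A1 would be O-alkylated with phenacyl bromide A2, and an NHC-catalysed crossed benzoin closure would give hydroxychromanone A3.
Dehydration and acid would give bromo-isoflavone A4, and a Heck reaction would add the side chain last.
Weakest would be the etherification/benzoin cascade: Rap–Stoermer aldol closure would compete under carbonate, and a 2,6-dioxygenated aldehyde would form its Breslow intermediate reluctantly.
The three MOM ethers would add length without complexity and would leave no early entry for the acid-labile side chain.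
The chlorosulfite dehydration of the tertiary ketol could end in substitution instead of the chromone.

The new route reads ring A with its acyl carbon C4 as a folded tetraketide: the oxygens on C5, C7 and C8a alternate as in an arylacetyl-primed triacetate chain. That chain is assembled on triacetic acid lactone, whose 2-pyrone masks three of the carbonyl groups, with ring B and the finished side chain already attached. Magnesium methoxide then opens the pyrone and re-closes it by Claisen condensation (C4a to C8a), so one aromatic ring is made from another and the phloroglucinol ring appears with free hydroxyls under base alone. No ether tether, benzoin closure, ketol dehydration or MOM group is needed; ring C is closed last by a one-carbon condensation.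

Key step: step 5

Remark: positions 3 and 5 of the 4-methoxyphenyl ring are equivalent, so the hydroxyl may be placed on either; compounds 1, 6 and 8 are taken as commercial.

Step 1
Reactants: 1 methyl (3-bromo-4-methoxyphenyl)acetate
Product: 3 methyl (3-bromo-5-formyl-4-methoxyphenyl)acetate, via α-chloro ether 2 (not isolated)
Conditions: Cl2CHOMe (1.5 equiv), TiCl4 (2.5 equiv), CH2Cl2, −10 → 0 °C; then ice-water
Reagents that add atoms: dichloromethyl methyl ether, COC(Cl)Cl (formyl carbon of 3; Cl and MeO of 2 only); water, O (formyl oxygen of 3)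
Why: Rieche formylation (Friedel–Crafts type): the methoxy group is the only strong activator and its para position is blocked, so the TiCl4-activated chloro(methoxy)methyl cation should enter at the free ortho position C5, and hydrolysis of the α-chloro ether should give the aldehyde with no stereocentre left.

Step 2
Reactants: 3 methyl (3-bromo-5-formyl-4-methoxyphenyl)acetate
Product: 5 methyl (3-bromo-5-hydroxy-4-methoxyphenyl)acetate, via aryl formate 4 (not isolated)
Conditions: mCPBA (1.4 equiv), CH2Cl2, 0 °C → rt; aq. Na2S2O3/NaHCO3 wash; then K2CO3 (0.2 equiv), MeOH, 0 °C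
Reagents that add atoms: 3-chloroperoxybenzoic acid (mCPBA), O=C(OO)c1cccc(Cl)c1
Why: Baeyer–Villiger oxidation (Dakin type): in the Criegee adduct the ortho-methoxyaryl group should migrate in preference to hydrogen, and the aryl formate should be cleaved by catalytic methoxide without touching the methyl ester or the aryl bromide.

Step 3
Reactants: 5 methyl (3-bromo-5-hydroxy-4-methoxyphenyl)acetate; 6 2-methylbut-3-en-2-ol (2.5 equiv)
Product: 7 methyl {3-hydroxy-5-[(1E)-3-hydroxy-3-methylbut-1-en-1-yl]-4-methoxyphenyl}acetate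
Conditions: Pd(OAc)2 (4 mol%), P(o-tol)3 (8 mol%), Et3N (3 equiv), DMF, 95 °C, Ar
Reagents that add atoms: none
Why: Mizoroki–Heck reaction on a simple aryl bromide: oxidative addition to zerovalent palladium, syn carbopalladation at the terminal alkene carbon and syn β-hydride elimination should give only the (E)-alkene, and the tertiary carbinol has no hydrogen that would allow isomerisation to a ketone.

Step 4
Reactants: 7 methyl {3-hydroxy-5-[(1E)-3-hydroxy-3-methylbut-1-en-1-yl]-4-methoxyphenyl}acetate; 8 4-hydroxy-6-methyl-2H-pyran-2-one (triacetic acid lactone, 4.2 equiv)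
Product: 9 4-hydroxy-6-(3-{3-hydroxy-5-[(1E)-3-hydroxy-3-methylbut-1-en-1-yl]-4-methoxyphenyl}-2-oxopropyl)-2H-pyran-2-one
Conditions: 8, LiN(i-Pr)2 (8.4 equiv), THF, −78 → −20 °C; then 7 in THF, −78 → 0 °C, 3 h; AcOH quench at −20 °C, water
Reagents that add atoms: none
Why: Claisen-type C-acylation of the pyrone dianion at its 6-methyl carbon (the terminus of the vinylogous enolate) by the methyl ester; the two hydroxyl groups of 7 and the acidic methylene of the product each take up one equivalent of dianion, which is why an excess is used, and the (E)-alkene and the tertiary alkoxide are inert to the base.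

Step 5 (key step)
Reactants: 9 4-hydroxy-6-(3-{3-hydroxy-5-[(1E)-3-hydroxy-3-methylbut-1-en-1-yl]-4-methoxyphenyl}-2-oxopropyl)-2H-pyran-2-one
Product: 11 2-{3-hydroxy-5-[(1E)-3-hydroxy-3-methylbut-1-en-1-yl]-4-methoxyphenyl}-1-(2,4,6-trihydroxyphenyl)ethan-1-one, via triketo ester 10 (not isolated)
Conditions: Mg(OMe)2 (6 equiv), dry MeOH, 65 °C, Ar, 8 h; AcOH to pH 4–5 at 0 °C
Reagents that add atoms: magnesium methoxide, C[O-].C[O-].[Mg+2] (MeO of 10 only)
Why: Methoxide opens the lactone of 9 at its carbonyl carbon (the future C8a) and gives the methyl 3,5,7-trioxo ester 10, held as a chelate of divalent magnesium. In this open tetraketide the methylene C4a between the C4 and C5 carbonyl groups is the most acidic carbon, and its magnesium enolate attacks the ester carbon C8a in a Claisen (Dieckmann-type) condensation, a 6-exo-trig closure that forms the C4a–C8a bond and ring A; loss of methoxide and enolisation of the 2-acylcyclohexane-1,3,5-trione to the phloroglucinol should make the step irreversible. The closest known reaction type is the magnesium methoxide cyclisation of 6-(2-oxoalkyl)-4-hydroxy-2-pyrones and of 3,5,7-triketo esters to acylphloroglucinols, the laboratory counterpart of the chalcone synthase fold. No stereocentre is formed. The step needs Claisen closure (C4a to C8a) to win over the aldol closures C8 to C4 and C3 to C7 and over retro-Claisen cleavage: chelation lowers the electrophilicity of the ketones and holds C4a next to the ester, and dry methoxide keeps the ester from hydrolysis, whereas aqueous hydroxide would favour the aldol path. The phenol, the tertiary allylic alcohol and the (E)-alkene are inert to methoxide, and the three hydroxyl groups of ring A are set free without any protecting group.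

Step 6
Reactants: 11 2-{3-hydroxy-5-[(1E)-3-hydroxy-3-methylbut-1-en-1-yl]-4-methoxyphenyl}-1-(2,4,6-trihydroxyphenyl)ethan-1-one
Product: 13 5,7-dihydroxy-3-{3-hydroxy-5-[(1E)-3-hydroxy-3-methylbut-1-en-1-yl]-4-methoxyphenyl}-4H-chromen-4-one (target), via enaminone 12 (not isolated)
Conditions: Me2NCH(OMe)2 (3 equiv), THF, 0 → 60 °C, 4 h; then pH 6 phosphate buffer
Reagents that add atoms: N,N-dimethylformamide dimethyl acetal, COC(OC)N(C)C (C2 of 13; Me2N of 12 only)
Why: Enaminone condensation and chromone annulation (the amide acetal isoflavone synthesis from a deoxybenzoin): the benzylic methylene C3 is the only acidic C–H position, a chelated ortho-hydroxyl should add to C2 of the enaminone and dimethylamine should leave to close ring C, the two ortho-hydroxyls being equivalent, and the non-acidic medium spares the tertiary allylic alcohol.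

Compound list
1 | methyl (3-bromo-4-methoxyphenyl)acetate | COC(=O)Cc1ccc(OC)c(Br)c1 | starting material
2 | methyl {3-bromo-5-[chloro(methoxy)methyl]-4-methoxyphenyl}acetate (racemic, not isolated) | COC(=O)Cc1cc(Br)c(OC)c(C(Cl)OC)c1 | intermediate
3 | methyl (3-bromo-5-formyl-4-methoxyphenyl)acetate | COC(=O)Cc1cc(Br)c(OC)c(C=O)c1 | intermediate
4 | methyl [3-bromo-5-(formyloxy)-4-methoxyphenyl]acetate (not isolated) | COC(=O)Cc1cc(Br)c(OC)c(OC=O)c1 | intermediate
5 | methyl (3-bromo-5-hydroxy-4-methoxyphenyl)acetate | COC(=O)Cc1cc(Br)c(OC)c(O)c1 | intermediate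
6 | 2-methylbut-3-en-2-ol | C=CC(C)(C)O | starting material
7 | methyl {3-hydroxy-5-[(1E)-3-hydroxy-3-methylbut-1-en-1-yl]-4-methoxyphenyl}acetate | COC(=O)Cc1cc(O)c(OC)c(/C=C/C(C)(C)O)c1 | intermediate
8 | 4-hydroxy-6-methyl-2H-pyran-2-one (triacetic acid lactone) | CC1=CC(O)=CC(=O)O1 | starting material
9 | 4-hydroxy-6-(3-{3-hydroxy-5-[(1E)-3-hydroxy-3-methylbut-1-en-1-yl]-4-methoxyphenyl}-2-oxopropyl)-2H-pyran-2-one | O=C(CC1=CC(O)=CC(=O)O1)Cc1cc(O)c(OC)c(/C=C/C(C)(C)O)c1 | intermediate
10 | methyl 8-{3-hydroxy-5-[(1E)-3-hydroxy-3-methylbut-1-en-1-yl]-4-methoxyphenyl}-3,5,7-trioxooctanoate (magnesium chelate in the flask, not isolated) | COC(=O)CC(=O)CC(=O)CC(=O)Cc1cc(O)c(OC)c(/C=C/C(C)(C)O)c1 | intermediate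
11 | 2-{3-hydroxy-5-[(1E)-3-hydroxy-3-methylbut-1-en-1-yl]-4-methoxyphenyl}-1-(2,4,6-trihydroxyphenyl)ethan-1-one | O=C(Cc1cc(O)c(OC)c(/C=C/C(C)(C)O)c1)c1c(O)cc(O)cc1O | intermediate
12 | 3-(dimethylamino)-2-{3-hydroxy-5-[(1E)-3-hydroxy-3-methylbut-1-en-1-yl]-4-methoxyphenyl}-1-(2,4,6-trihydroxyphenyl)prop-2-en-1-one (enamine geometry not defined, not isolated) | CN(C)C=C(C(=O)c1c(O)cc(O)cc1O)c1cc(O)c(OC)c(/C=C/C(C)(C)O)c1 | intermediate
13 | 5,7-dihydroxy-3-{3-hydroxy-5-[(1E)-3-hydroxy-3-methylbut-1-en-1-yl]-4-methoxyphenyl}-4H-chromen-4-one | COc1c(O)cc(-c2coc3cc(O)cc(O)c3c2=O)cc1/C=C/C(C)(C)O | target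

Total step count: 6. Longest linear sequence: 6 steps (1 to 13).

Steps most likely to fail

1. Step 5 (key step). The open triketo ester may close by aldol condensation, or be cut by retro-Claisen attack of methoxide, instead of folding in the Claisen sense. The fallback sets out from 5 and moves all acidic operations ahead of the side chain. Saponification (LiOH, THF/H2O) would give (3-bromo-5-hydroxy-4-methoxyphenyl)acetic acid F1. Friedel–Crafts acylation of phloroglucinol with F1 (neat BF3·OEt2, 85 °C) would give 2-(3-bromo-5-hydroxy-4-methoxyphenyl)-1-(2,4,6-trihydroxyphenyl)ethan-1-one F2. The Heck reaction of F2 with 6 under the conditions of step 3 would come back to the route at 11.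

2. Step 4. Proton transfer from the benzylic ester position to the dianion, or poor solubility of the lithium salts of 7, may outrun acylation. The fallback sets out from 7 and replaces the ester by a faster electrophile. Reduction with diisobutylaluminium hydride (i-Bu2AlH, CH2Cl2, −78 °C) would give {3-hydroxy-5-[(1E)-3-hydroxy-3-methylbut-1-en-1-yl]-4-methoxyphenyl}acetaldehyde F3. Aldol addition of the dianion of 8 to F3 would give rac-4-hydroxy-6-(2-hydroxy-3-{3-hydroxy-5-[(1E)-3-hydroxy-3-methylbut-1-en-1-yl]-4-methoxyphenyl}propyl)-2H-pyran-2-one F4. Parikh–Doering oxidation (SO3·pyridine, DMSO, Et3N) would come back to the route at 9.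

3. Step 1. Formylation may be slow at the hindered position next to the methoxy group, or the Lewis acid may cleave the methyl ether. The fallback sets out from 1 and bypasses 3. Nitration ortho to the methoxy group (HNO3, AcOH, 15 °C) would give methyl (3-bromo-4-methoxy-5-nitrophenyl)acetate F5. Reduction (Fe, NH4Cl, EtOH/H2O) would give methyl (3-amino-5-bromo-4-methoxyphenyl)acetate F6. Diazotisation (NaNO2, aq. H2SO4, 0 °C) would give 3-bromo-2-methoxy-5-(2-methoxy-2-oxoethyl)benzenediazonium hydrogen sulfate F7, and hydroxy-dediazoniation (Cu2O, Cu(NO3)2, H2O) would come back to the route at 5.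

Further compounds
F1 | step 5 | (3-bromo-5-hydroxy-4-methoxyphenyl)acetic acid | OC(=O)Cc1cc(Br)c(OC)c(O)c1
F2 | step 5 | 2-(3-bromo-5-hydroxy-4-methoxyphenyl)-1-(2,4,6-trihydroxyphenyl)ethan-1-one | O=C(Cc1cc(Br)c(OC)c(O)c1)c1c(O)cc(O)cc1O
F3 | step 4 | {3-hydroxy-5-[(1E)-3-hydroxy-3-methylbut-1-en-1-yl]-4-methoxyphenyl}acetaldehyde | O=CCc1cc(O)c(OC)c(/C=C/C(C)(C)O)c1
F4 | step 4 | rac-4-hydroxy-6-(2-hydroxy-3-{3-hydroxy-5-[(1E)-3-hydroxy-3-methylbut-1-en-1-yl]-4-methoxyphenyl}propyl)-2H-pyran-2-one | OC(CC1=CC(O)=CC(=O)O1)Cc1cc(O)c(OC)c(/C=C/C(C)(C)O)c1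
F5 | step 1 | methyl (3-bromo-4-methoxy-5-nitrophenyl)acetate | COC(=O)Cc1cc(Br)c(OC)c([N+](=O)[O-])c1
F6 | step 1 | methyl (3-amino-5-bromo-4-methoxyphenyl)acetate | COC(=O)Cc1cc(Br)c(OC)c(N)c1
F7 | step 1 | 3-bromo-2-methoxy-5-(2-methoxy-2-oxoethyl)benzenediazonium hydrogen sulfate | COC(=O)Cc1cc(Br)c(OC)c([N+]#N)c1.OS(=O)(=O)[O-]
A1 | direct plan | 2-hydroxy-4,6-bis(methoxymethoxy)benzaldehyde | O=Cc1c(O)cc(OCOC)cc1OCOC
A2 | direct plan | 2-bromo-1-[3-bromo-4-methoxy-5-(methoxymethoxy)phenyl]ethanone | O=C(CBr)c1cc(OCOC)c(OC)c(Br)c1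
A3 | direct plan | rac-3-[3-bromo-4-methoxy-5-(methoxymethoxy)phenyl]-3-hydroxy-5,7-bis(methoxymethoxy)-2,3-dihydro-4H-chromen-4-one | O=C1c2c(OCOC)cc(OCOC)cc2OCC1(O)c1cc(OCOC)c(OC)c(Br)c1
A4 | direct plan | 3-(3-bromo-5-hydroxy-4-methoxyphenyl)-5,7-dihydroxy-4H-chromen-4-one | O=c1c(-c2cc(O)c(OC)c(Br)c2)coc2cc(O)cc(O)c12
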